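**Retrosynthetic overview**

1. The target is taken back to its penta-benzyl ether (global hydrogenolysis last), and the C5 side chain is cut at the aryl–CH2 bond (Heck reaction of a C5 bromide with a 1-arylallyl alcohol).
2. The 3-aroyl-2,3-dihydrobenzofuran is treated as the ring-contraction isomer of a 2,4-diaryl-2H-chromene: shifting ring A (C3a) back from C3 to the ketone carbon gives the pyran O1–C2–C3=C4–C4a–C8a. In the forward direction a trivalent iodine reagent contracts this temporary ring and sets C3 trans to C2.
3. The chromene comes from a racemic 2-(1-hydroxy-1,3-diarylallyl)phenol by closing O1–C2 under a chiral Brønsted acid; this is the only enantioselective step.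
4. Enabling feature: O1 on C7a is ortho to C3a, and C3a and the ketone carbon both sit on C3. With ring A parked on the ketone carbon, C2–C3–C(ketone) is a 1,3-diarylallyl unit, stabilised at C2 by the 4-oxygenated phenyl and at the other end by the 2,4-dioxygenated phenyl. Its cation is the protonated vinylogous ortho-quinone methide of ring A, and O1 closes onto C2 by oxa-6π electrocyclisation.
5. The carbinol comes from a 2'-hydroxychalcone (Claisen–Schmidt) and an aryl Grignard reagent. Ring order: all benzene rings are bought, the temporary pyran ring is closed first, then it is contracted to the furan ring.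

Key step: step 4

Remarks. Atom numbers are those of the dihydrobenzofuran of the target (O1, C2, C3, C3a, C4 to C7, C7a; ring A is the benzo ring). In the chromene intermediates C4 is the future ketone carbon and C4a the future C3a. The sense of induction of the chiral acid in step 4 cannot be assigned in advance; the catalyst antipode that proves to favour the (S)-chromene is taken.

**Route**

Step 1
Reactants: 1 1-(5-bromo-2-hydroxyphenyl)ethan-1-one; 2 4-(benzyloxy)benzaldehyde
Product: 3 (2E)-3-[4-(benzyloxy)phenyl]-1-(5-bromo-2-hydroxyphenyl)prop-2-en-1-one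
Conditions: KOH (50% aq), EtOH, rt
Reagents that add atoms: none
Why: Claisen–Schmidt condensation of the methyl ketone with the non-enolisable aldehyde; the conjugated E-alkene forms under thermodynamic control and the phenoxide present in the basic medium does not close to the flavanone.

Step 2
Reactants: 4 4-bromobenzene-1,3-diol
Product: 5 2,4-bis(benzyloxy)-1-bromobenzene
Conditions: BnBr (2.2 equiv), K2CO3, DMF, 60 °C
Reagents that add atoms: benzyl bromide, BrCc1ccccc1
Why: Williamson etherification of both phenols; the benzyl ethers should survive the Grignard, acid and iodine steps and leave with the others in step 8.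

Step 3
Reactants: 3 (2E)-3-[4-(benzyloxy)phenyl]-1-(5-bromo-2-hydroxyphenyl)prop-2-en-1-one; 5 2,4-bis(benzyloxy)-1-bromobenzene
Product: 7 2-{(2E)-1-[2,4-bis(benzyloxy)phenyl]-3-[4-(benzyloxy)phenyl]-1-hydroxyprop-2-en-1-yl}-4-bromophenol (racemic), via arylmagnesium bromide 6 (not isolated)
Conditions: 5 (2.6 equiv), Mg, THF, 45 °C; CeCl3, THF, −78 °C; then 3, −78 → 0 °C; aq NaHCO3
Reagents that add atoms: none
Why: Grignard formation followed by CeCl3-promoted 1,2-addition to the enone carbonyl (organocerium-type addition): the first equivalent of 6 only deprotonates the phenol, the cerium reagent suppresses conjugate addition and halogen–metal exchange at the ring A bromide, the carbinol centre is made racemic on purpose because it is erased in step 4, and the bicarbonate work-up avoids premature acid-triggered ionisation.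

Step 4
Reactants: 7 2-{(2E)-1-[2,4-bis(benzyloxy)phenyl]-3-[4-(benzyloxy)phenyl]-1-hydroxyprop-2-en-1-yl}-4-bromophenol
Product: 9 (2S)-2-[4-(benzyloxy)phenyl]-4-[2,4-bis(benzyloxy)phenyl]-6-bromo-2H-chromene, via ortho-quinone methide 8 (not isolated)
Conditions: 3,3'-bis(2,4,6-triisopropylphenyl)-1,1'-binaphthalene-2,2'-diyl N-(trifluoromethylsulfonyl)phosphoramidate (5 mol%, of the hand appropriate for 9), 4 Å MS, toluene, −78 °C; then Et3N
Reagents that add atoms: none
Why: The strong chiral Brønsted acid protonates the tertiary hydroxyl of 7, water leaves, and the resulting 1,3-diarylallyl cation, which is the O-protonated form of the vinylogous ortho-quinone methide 8, stays hydrogen-bonded to the chiral phosphoramide anion as a contact ion pair. The pyran ring then closes by a thermal oxa-6π electrocyclisation of 8 (equivalently, 6-endo capture of the allyl cation by the ring A oxygen), which forms O1–C2 and regenerates the acid. The closest known reaction type is the chiral N-triflylphosphoramide-catalysed dehydrative allylic etherification of 2-(1-hydroxy-1,3-diarylallyl)phenols to 2,4-diaryl-2H-chromenes. The single new stereocentre, C2, is under catalyst control: the anion bound to the ring A oxygen blocks one face of the planar styryl terminus during closure, and the carbinol stereocentre of racemic 7 is erased on ionisation. The step needs O1–C2 closure rather than capture at the carbinol carbon (a four-membered ring, geometrically excluded) or Friedel–Crafts closure to an indene (disfavoured because the only free ortho position of the resorcinol ring is meta to both ether oxygens). Enantioselectivity needs a tight ion pair and no racemic background, which the non-polar solvent, −78 °C and the free phenol as anchor are meant to secure, while the electron-rich aryl groups at both allyl termini make ionisation possible at this temperature.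

Step 5
Reactants: 9 (2S)-2-[4-(benzyloxy)phenyl]-4-[2,4-bis(benzyloxy)phenyl]-6-bromo-2H-chromene
Product: 11 {(2S,3S)-2-[4-(benzyloxy)phenyl]-5-bromo-2,3-dihydro-1-benzofuran-3-yl}[2,4-bis(benzyloxy)phenyl]methanone, via methoxy iodane adduct 10 (not isolated)
Conditions: PhI(OH)OTs (1.1 equiv), MeOH–CH2Cl2–H2O (9:9:1), −20 → 0 °C; aq NaHCO3
Reagents that add atoms: water, O (becomes the ketone oxygen)
Why: Oxidative ring contraction by 1,2-aryl shift with a trivalent iodine reagent (the reaction type known for 1,2-dihydronaphthalenes to indanes, for flavanone enol ethers to 2-aryl-2,3-dihydrobenzofuran-3-carboxylates and for 1,1-diarylalkenes to α-aryl ketones): the iodine electrophile adds to C3 anti to the C2 aryl, methanol caps the doubly benzylic C4 cation trans to give 10, and in the conformer with the C3–I bond equatorial only the ring bond C4–C4a is antiperiplanar to it, so ring A and not the resorcinol ring migrates from C4 to C3 with inversion and loss of PhI; C4 becomes the ketone after hydrolysis of the methoxy-oxocarbenium ion by the water present, C2 is untouched, and C3 is set trans to the C2 aryl both by the stereospecific shift and by the thermodynamic preference of this enolisable centre.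

Step 6
Reactants: 12 2,4-bis(benzyloxy)benzaldehyde
Product: 13 1-[2,4-bis(benzyloxy)phenyl]prop-2-en-1-ol (racemic)
Conditions: CH2=CHMgBr, THF, 0 °C; aq NH4Cl
Reagents that add atoms: vinylmagnesium bromide, C=C[Mg]Br
Why: Grignard 1,2-addition to the aldehyde; the carbinol stereocentre is racemic and is destroyed in step 7.

Step 7
Reactants: 11 {(2S,3S)-2-[4-(benzyloxy)phenyl]-5-bromo-2,3-dihydro-1-benzofuran-3-yl}[2,4-bis(benzyloxy)phenyl]methanone; 13 1-[2,4-bis(benzyloxy)phenyl]prop-2-en-1-ol
Product: 15 1-[2,4-bis(benzyloxy)phenyl]-3-{(2S,3S)-2-[4-(benzyloxy)phenyl]-3-[2,4-bis(benzyloxy)benzoyl]-2,3-dihydro-1-benzofuran-5-yl}propan-1-one, via enol 14 (not isolated)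
Conditions: Pd(OAc)2 (5 mol%), n-Bu4NCl, NaHCO3, DMF, 70 °C
Reagents that add atoms: none
Why: Heck reaction of an aryl bromide with a secondary allylic alcohol: the ring A–Pd species adds to the terminal alkene carbon, β-hydride elimination towards the carbinol C–H gives enol 14, which tautomerises to the saturated ketone, so the dihydrochalcone chain arises without a separate reduction; no stereocentre is formed, and the weak bicarbonate base is chosen so that the enolisable C3–H next to the C2–O1 bond is not ionised.

Step 8
Reactants: 15 1-[2,4-bis(benzyloxy)phenyl]-3-{(2S,3S)-2-[4-(benzyloxy)phenyl]-3-[2,4-bis(benzyloxy)benzoyl]-2,3-dihydro-1-benzofuran-5-yl}propan-1-one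
Product: 16 1-(2,4-dihydroxyphenyl)-3-[(2S,3S)-3-(2,4-dihydroxybenzoyl)-2-(4-hydroxyphenyl)-2,3-dihydro-1-benzofuran-5-yl]propan-1-one (CNP0136359.1)
Conditions: H2 (1 atm), 10% Pd/C, EtOAc–MeOH, rt
Reagents that add atoms: none
Why: Hydrogenolysis of the five aryl benzyl ethers over Pd/C under neutral conditions; these cleave faster than the cyclic secondary benzylic C2–O1 bond and the two ortho-hydroxyaryl ketones are left intact (as in global debenzylations of flavanones, flavan-3-ols and dihydrobenzofuran neolignans), no stereocentre is touched, and neither acid nor base is present that could open the furan ring.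

**Compound list**

1 | 1-(5-bromo-2-hydroxyphenyl)ethan-1-one | CC(=O)c1cc(Br)ccc1O | starting material
2 | 4-(benzyloxy)benzaldehyde | O=Cc1ccc(OCc2ccccc2)cc1 | starting material
3 | (2E)-3-[4-(benzyloxy)phenyl]-1-(5-bromo-2-hydroxyphenyl)prop-2-en-1-one | O=C(/C=C/c1ccc(OCc2ccccc2)cc1)c1cc(Br)ccc1O | intermediate
4 | 4-bromobenzene-1,3-diol | Oc1ccc(Br)c(O)c1 | starting material
5 | 2,4-bis(benzyloxy)-1-bromobenzene | Brc1ccc(OCc2ccccc2)cc1OCc1ccccc1 | intermediate
6 | [2,4-bis(benzyloxy)phenyl]magnesium bromide (formed in the flask, not isolated) | Br[Mg]c1ccc(OCc2ccccc2)cc1OCc1ccccc1 | intermediate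
7 | 2-{(2E)-1-[2,4-bis(benzyloxy)phenyl]-3-[4-(benzyloxy)phenyl]-1-hydroxyprop-2-en-1-yl}-4-bromophenol (racemic) | OC(/C=C/c1ccc(OCc2ccccc2)cc1)(c1ccc(OCc2ccccc2)cc1OCc1ccccc1)c1cc(Br)ccc1O | intermediate
8 | 6-{(2E)-1-[2,4-bis(benzyloxy)phenyl]-3-[4-(benzyloxy)phenyl]prop-2-en-1-ylidene}-4-bromocyclohexa-2,4-dien-1-one, styryl group cis to the ring carbonyl (formed in the flask, not isolated) | O=C1C=CC(Br)=C/C1=C(/C=C/c1ccc(OCc2ccccc2)cc1)c1ccc(OCc2ccccc2)cc1OCc1ccccc1 | intermediate
9 | (2S)-2-[4-(benzyloxy)phenyl]-4-[2,4-bis(benzyloxy)phenyl]-6-bromo-2H-chromene | Brc1ccc2c(c1)C(c1ccc(OCc3ccccc3)cc1OCc1ccccc1)=C[C@@H](c1ccc(OCc3ccccc3)cc1)O2 | intermediate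
10 | adduct of 9: 2-[4-(benzyloxy)phenyl]-4-[2,4-bis(benzyloxy)phenyl]-6-bromo-4-methoxy-3-[phenyl(tosyloxy)iodanyl]chromane, iodine on C3 anti to the C2 aryl and methoxy on C4 anti to iodine (formed in the flask, not isolated) | CO[C@@]1(c2ccc(OCc3ccccc3)cc2OCc2ccccc2)[C@H]([I](c2ccccc2)OS(=O)(=O)c2ccc(C)cc2)[C@@H](c2ccc(OCc3ccccc3)cc2)Oc2ccc(Br)cc21 | intermediate
11 | {(2S,3S)-2-[4-(benzyloxy)phenyl]-5-bromo-2,3-dihydro-1-benzofuran-3-yl}[2,4-bis(benzyloxy)phenyl]methanone | Brc1ccc2c(c1)[C@H](C(=O)c1ccc(OCc3ccccc3)cc1OCc1ccccc1)[C@@H](c1ccc(OCc3ccccc3)cc1)O2 | intermediate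
12 | 2,4-bis(benzyloxy)benzaldehyde | O=Cc1ccc(OCc2ccccc2)cc1OCc1ccccc1 | starting material
13 | 1-[2,4-bis(benzyloxy)phenyl]prop-2-en-1-ol (racemic) | C=CC(O)c1ccc(OCc2ccccc2)cc1OCc1ccccc1 | intermediate
14 | (1Z)-1-[2,4-bis(benzyloxy)phenyl]-3-{(2S,3S)-2-[4-(benzyloxy)phenyl]-3-[2,4-bis(benzyloxy)benzoyl]-2,3-dihydro-1-benzofuran-5-yl}prop-1-en-1-ol, alkene geometry immaterial (formed in the flask, not isolated) | O/C(=C\Cc1ccc2c(c1)[C@H](C(=O)c1ccc(OCc3ccccc3)cc1OCc1ccccc1)[C@@H](c1ccc(OCc3ccccc3)cc1)O2)c1ccc(OCc2ccccc2)cc1OCc1ccccc1 | intermediate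
15 | 1-[2,4-bis(benzyloxy)phenyl]-3-{(2S,3S)-2-[4-(benzyloxy)phenyl]-3-[2,4-bis(benzyloxy)benzoyl]-2,3-dihydro-1-benzofuran-5-yl}propan-1-one | O=C(CCc1ccc2c(c1)[C@H](C(=O)c1ccc(OCc3ccccc3)cc1OCc1ccccc1)[C@@H](c1ccc(OCc3ccccc3)cc1)O2)c1ccc(OCc2ccccc2)cc1OCc1ccccc1 | intermediate
16 | 1-(2,4-dihydroxyphenyl)-3-[(2S,3S)-3-(2,4-dihydroxybenzoyl)-2-(4-hydroxyphenyl)-2,3-dihydro-1-benzofuran-5-yl]propan-1-one | O=C(CCc1ccc2c(c1)[C@H](C(=O)c1ccc(O)cc1O)[C@@H](c1ccc(O)cc1)O2)c1ccc(O)cc1O | target

**Step count and risks**

Total steps: 8. Longest linear sequence: 6 steps (1 → 3 → 7 → 9 → 11 → 15 → 16).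

Steps most likely to fail:

1. Step 4 (key step). The carbinol ionises so easily that an uncatalysed or achiral-acid-promoted closure (on silica, on glass, during the work-up of step 3) or a loosely held ion pair could erode the enantiomeric purity, and the chromene could re-ionise and racemise before the quench.

2. Step 5. The iodine reagent could instead abstract hydride from C2 (aromatisation to a benzopyrylium ion), the C4 cation could be captured twice by solvent without the 1,2-shift, or the reagent could attack the dialkoxyarene rings. The fallback replaces the one-step oxidative shift by a dihydroxylation and semipinacol sequence; it sets out from 9 and comes back at 11. OsO4 (cat.) with N-methylmorpholine N-oxide in acetone–water should dihydroxylate the C3=C4 bond on the face anti to the C2 aryl to give the cis diol (2R,3R)-2-[4-(benzyloxy)phenyl]-4-[2,4-bis(benzyloxy)phenyl]-6-bromo-3,4-dihydro-2H-chromene-3,4-diol F1. MsCl and Et3N at −20 °C should sulfonylate only the secondary hydroxyl to give the 3-methanesulfonate F2. Et3Al in CH2Cl2 at −78 °C should then drive the semipinacol migration of ring A from C4 to C3 with loss of mesylate to give 11.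

3. Step 7. Base and heat could enolise C3 and expel the ring A phenoxide by β-elimination (irreversible ring opening), and β-hydride elimination away from the carbinol would give an allylic alcohol instead of the ketone. The fallback is a base-free reductive coupling; it sets out from 11 and 13 and comes back at 15. Alcohol 13 would be oxidised with MnO2 in CH2Cl2 to the enone 1-[2,4-bis(benzyloxy)phenyl]prop-2-en-1-one F3. Nickel-catalysed reductive conjugate addition of bromide 11 to F3 (NiCl2(dme), neocuproine, Mn powder, Et3SiCl, DMF, rt) should give the triethylsilyl enol ether of 15 F4, which dilute citric acid in THF–water would hydrolyse to 15.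

**Further compounds**

F1 | step 5 | (2R,3R)-2-[4-(benzyloxy)phenyl]-4-[2,4-bis(benzyloxy)phenyl]-6-bromo-3,4-dihydro-2H-chromene-3,4-diol, hydroxyls cis to each other and anti to the C2 aryl | O[C@]1(c2ccc(OCc3ccccc3)cc2OCc2ccccc2)[C@H](O)[C@@H](c2ccc(OCc3ccccc3)cc2)Oc2ccc(Br)cc21
F2 | step 5 | (2R,3R)-2-[4-(benzyloxy)phenyl]-4-[2,4-bis(benzyloxy)phenyl]-6-bromo-4-hydroxy-3,4-dihydro-2H-chromen-3-yl methanesulfonate, 4-hydroxyl anti to the C2 aryl | O[C@]1(c2ccc(OCc3ccccc3)cc2OCc2ccccc2)[C@H](OS(C)(=O)=O)[C@@H](c2ccc(OCc3ccccc3)cc2)Oc2ccc(Br)cc21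
F3 | step 7 | 1-[2,4-bis(benzyloxy)phenyl]prop-2-en-1-one | C=CC(=O)c1ccc(OCc2ccccc2)cc1OCc1ccccc1
F4 | step 7 | [(1Z)-1-[2,4-bis(benzyloxy)phenyl]-3-{(2S,3S)-2-[4-(benzyloxy)phenyl]-3-[2,4-bis(benzyloxy)benzoyl]-2,3-dihydro-1-benzofuran-5-yl}prop-1-en-1-yl]oxy(triethyl)silane | CC[Si](CC)(CC)O/C(=C\Cc1ccc2c(c1)[C@H](C(=O)c1ccc(OCc3ccccc3)cc1OCc1ccccc1)[C@@H](c1ccc(OCc3ccccc3)cc1)O2)c1ccc(OCc2ccccc2)cc1OCc1ccccc1
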